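**Retrosynthetic overview**
1. Chebulic acid 14 ⇐ 13 by global dealkylation (three ArOMe, two CO2Et); 13 ⇐ 12 by oxidative excision of the keto carbon.
2. Key disconnection: the C-3–O bond of lactone ring B ⇐ iodide-mediated anodic α-C–H oxylactonization of keto acid 10 (closes ring B, sets C-3 trans to C-4).
3. 10/9 ⇐ oxodiene 6 + enal 7 by a carbene-catalysed oxa-Diels–Alder reaction that sets C-4 and the succinate carbon C-2′ as a cis-dihydropyranone, opened with ethanol.
4. 6 ⇐ aldehyde 4 + ylide 5 (Wittig); 4 ⇐ ortho-magnesiation/formylation of ester 2 ⇐ acid chloride 1.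
5. Ring order: aromatic ring A is bought; the dihydropyranone ring is made and opened in step 4; lactone ring B is closed last, in step 5.

Assumption: the (5aR,10bS) antipode of the aminoindanol-derived triazolium salt is taken to give the (3S,4S) cycloadduct; if the sense of induction is the reverse, the equally available (5aS,10bR) antipode is used.
Assumption: compounds 1, 5 and 7 are bought as catalogue items.

**Route**

Step 1
Reactants: 1 3,4,5-trimethoxybenzoyl chloride
Product: 2 tert-butyl 3,4,5-trimethoxybenzoate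
Conditions: KOtBu (1.1 equiv), THF, 0 → 23 °C
Reagents that add atoms: potassium tert-butoxide, CC(C)(C)[O-].[K+]
Why: Acyl substitution of an aroyl chloride by tert-butoxide is fast and clean, and the tert-butyl ester survives the base, ylide and carbene steps and is removed by acid in the flask of the key step.

Step 2
Reactants: 2 tert-butyl 3,4,5-trimethoxybenzoate
Product: 4 tert-butyl 2-formyl-3,4,5-trimethoxybenzoate, via arylmagnesium chloride 3 (not isolated)
Conditions: TMPMgCl·LiCl (1.3 equiv), THF, 0 → 23 °C; then Me2NCHO, 0 → 23 °C; cold 1 M HCl work-up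
Reagents that add atoms: N,N-dimethylformamide, CN(C)C=O
Why: Directed ortho-magnesiation (Knochel–Hauser base) removes the hydrogen flanked by the ester and a methoxy group (both ortho positions are equivalent by symmetry) without attacking the hindered ester, and the arylmagnesium is formylated by DMF (Bouveault-type formylation).

Step 3
Reactants: 4 tert-butyl 2-formyl-3,4,5-trimethoxybenzoate; 5 ethyl 2-oxo-3-(triphenylphosphoranylidene)propanoate
Product: 6 tert-butyl 2-[(1E)-4-ethoxy-3,4-dioxobut-1-en-1-yl]-3,4,5-trimethoxybenzoate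
Conditions: toluene, 100 °C
Reagents that add atoms: none
Why: Wittig olefination with a keto-stabilised ylide gives the (E)-enone selectively under neutral conditions, so the base-sensitive β,γ-unsaturated α-keto ester forms without touching the ortho ester.

Step 4
Reactants: 6 tert-butyl 2-[(1E)-4-ethoxy-3,4-dioxobut-1-en-1-yl]-3,4,5-trimethoxybenzoate; 7 ethyl (2E)-4-oxobut-2-enoate
Product: 9 triethyl (2S,3S)-3-[6-(tert-butoxycarbonyl)-2,3,4-trimethoxyphenyl]-5-oxopentane-1,2,5-tricarboxylate, via cis-dihydropyranone 8 (not isolated)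
Conditions: (5aR,10bS)-2-mesityl-5a,10b-dihydro-4H,6H-indeno[2,1-b][1,2,4]triazolo[4,3-d][1,4]oxazin-2-ium chloride (10 mol%), N-methylmorpholine (20 mol%), toluene, 40 °C; then EtOH, 4-(dimethylamino)pyridine (20 mol%), 23 °C
Reagents that add atoms: ethanol, CCO
Why: In this N-heterocyclic-carbene-catalysed inverse-demand oxa-Diels–Alder reaction the carbene turns enal 7, by β-protonation, into a chiral azolium enolate that adds endo to the s-cis oxodiene, setting C-4 and C-2′ together as the cis-(3S,4S) enol lactone 8; ethanolysis of this activated lactone then opens the ring without touching either stereocentre.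

Step 5
Reactants: 9 triethyl (2S,3S)-3-[6-(tert-butoxycarbonyl)-2,3,4-trimethoxyphenyl]-5-oxopentane-1,2,5-tricarboxylate
Product: 12 diethyl (2S)-2-[(3S,4S)-3-(2-ethoxy-2-oxoacetyl)-5,6,7-trimethoxy-1-oxo-3,4-dihydro-1H-isochromen-4-yl]butanedioate, via keto acid 10 (not isolated), via iodo keto acid 11 (not isolated)
Conditions: CF3CO2H/CH2Cl2 (1:4), 23 °C, evaporate; then n-Bu4NI (0.3 equiv), 2,6-lutidine (1 equiv), n-Bu4NBF4 (0.1 M), MeCN/(CF3)2CHOH (9:1), graphite anode, Pt cathode, undivided cell, 5 mA cm-2, 2.2 F mol-1, 23 °C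
Reagents that add atoms: none
Why: Proposed new method: after acidolysis of the tert-butyl ester, iodide is oxidised at the anode to iodine (far below the potential of the trimethoxyarene), the lutidine-enolised α-keto ester is C-iodinated at the only ketone α-carbon to give 11, and the neighbouring benzoate displaces iodide in a 6-exo SN2 step that closes ring B and returns the mediator while protons are reduced to H2 at the cathode; the C-3 epimers of 11 interconvert by iodide exchange and enolisation, and the still acidic C-3 hydrogen of 12 equilibrates, so the product is the trans (3S) lactone in which the keto ester group lies anti to the C-4 side chain (held pseudo-axial by the peri methoxy group); the closest known reactions are the ammonium hypoiodite-catalysed α-oxyacylation and oxylactonization of ketones with peroxide oxidants, the lactonization of keto acids by trivalent iodine reagents, and halide-mediated indirect anodic α-functionalisation of ketones, none shown for an α-keto ester with a benzoic acid nucleophile.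

Step 6
Reactants: 12 diethyl (2S)-2-[(3S,4S)-3-(2-ethoxy-2-oxoacetyl)-5,6,7-trimethoxy-1-oxo-3,4-dihydro-1H-isochromen-4-yl]butanedioate
Product: 13 (3S,4S)-4-[(2S)-1,4-diethoxy-1,4-dioxobutan-2-yl]-5,6,7-trimethoxy-1-oxo-3,4-dihydro-1H-isochromene-3-carboxylic acid
Conditions: 30% aq H2O2 (3 equiv), THF/aq pH 7 phosphate buffer, 0 → 23 °C
Reagents that add atoms: hydrogen peroxide, OO
Why: Oxidative decarboxylative cleavage of the α-keto ester (hydroperoxide addition to the very electrophilic keto carbonyl, then a Baeyer–Villiger-type acyl shift) removes the one surplus carbon and leaves the C-3 carboxylic acid, after which C-3 is no longer readily epimerised.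

Step 7
Reactants: 13 (3S,4S)-4-[(2S)-1,4-diethoxy-1,4-dioxobutan-2-yl]-5,6,7-trimethoxy-1-oxo-3,4-dihydro-1H-isochromene-3-carboxylic acid
Product: 14 chebulic acid
Conditions: BBr3 (15 equiv), CH2Cl2, -78 → 23 °C; then H2O, 0 → 23 °C
Reagents that add atoms: none
Why: BBr3 dealkylates the three aryl methyl ethers and the two ethyl esters (Lewis acid activation, then bromide SN2 at the alkyl carbon), so no bond to a stereocentre is broken, and the six-membered aryl lactone persists under the acidic aqueous work-up.

**Compound list**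

1 | 3,4,5-trimethoxybenzoyl chloride | COc1cc(C(=O)Cl)cc(OC)c1OC | starting material
2 | tert-butyl 3,4,5-trimethoxybenzoate | COc1cc(C(=O)OC(C)(C)C)cc(OC)c1OC | intermediate
3 | [6-(tert-butoxycarbonyl)-2,3,4-trimethoxyphenyl]magnesium chloride (LiCl complex) | COc1cc(C(=O)OC(C)(C)C)c([Mg]Cl)c(OC)c1OC | intermediate
4 | tert-butyl 2-formyl-3,4,5-trimethoxybenzoate | COc1cc(C(=O)OC(C)(C)C)c(C=O)c(OC)c1OC | intermediate
5 | ethyl 2-oxo-3-(triphenylphosphoranylidene)propanoate | CCOC(=O)C(=O)C=P(c1ccccc1)(c1ccccc1)c1ccccc1 | starting material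
6 | tert-butyl 2-[(1E)-4-ethoxy-3,4-dioxobut-1-en-1-yl]-3,4,5-trimethoxybenzoate | CCOC(=O)C(=O)/C=C/c1c(C(=O)OC(C)(C)C)cc(OC)c(OC)c1OC | intermediate
7 | ethyl (2E)-4-oxobut-2-enoate | CCOC(=O)/C=C/C=O | starting material
8 | ethyl (3S,4S)-4-[6-(tert-butoxycarbonyl)-2,3,4-trimethoxyphenyl]-3-(2-ethoxy-2-oxoethyl)-2-oxo-3,4-dihydro-2H-pyran-6-carboxylate (3,4-cis) | CCOC(=O)C[C@@H]1C(=O)OC(C(=O)OCC)=C[C@@H]1c2c(C(=O)OC(C)(C)C)cc(OC)c(OC)c2OC | intermediate
9 | triethyl (2S,3S)-3-[6-(tert-butoxycarbonyl)-2,3,4-trimethoxyphenyl]-5-oxopentane-1,2,5-tricarboxylate | CCOC(=O)C[C@H](C(=O)OCC)[C@H](CC(=O)C(=O)OCC)c1c(C(=O)OC(C)(C)C)cc(OC)c(OC)c1OC | intermediate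
10 | triethyl (2S,3S)-3-(6-carboxy-2,3,4-trimethoxyphenyl)-5-oxopentane-1,2,5-tricarboxylate | CCOC(=O)C[C@H](C(=O)OCC)[C@H](CC(=O)C(=O)OCC)c1c(C(=O)O)cc(OC)c(OC)c1OC | intermediate
11 | triethyl (2S,3S)-3-(6-carboxy-2,3,4-trimethoxyphenyl)-4-iodo-5-oxopentane-1,2,5-tricarboxylate (both C-4 epimers) | CCOC(=O)C[C@H](C(=O)OCC)[C@H](C(I)C(=O)C(=O)OCC)c1c(C(=O)O)cc(OC)c(OC)c1OC | intermediate
12 | diethyl (2S)-2-[(3S,4S)-3-(2-ethoxy-2-oxoacetyl)-5,6,7-trimethoxy-1-oxo-3,4-dihydro-1H-isochromen-4-yl]butanedioate (3,4-trans) | CCOC(=O)C[C@H](C(=O)OCC)[C@H]1c2c(cc(OC)c(OC)c2OC)C(=O)O[C@@H]1C(=O)C(=O)OCC | intermediate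
13 | (3S,4S)-4-[(2S)-1,4-diethoxy-1,4-dioxobutan-2-yl]-5,6,7-trimethoxy-1-oxo-3,4-dihydro-1H-isochromene-3-carboxylic acid | CCOC(=O)C[C@H](C(=O)OCC)[C@H]1c2c(cc(OC)c(OC)c2OC)C(=O)O[C@@H]1C(=O)O | intermediate
14 | chebulic acid, (2S)-2-[(3S,4S)-3-carboxy-5,6,7-trihydroxy-1-oxo-3,4-dihydro-1H-isochromen-4-yl]butanedioic acid | O=C(O)C[C@H](C(=O)O)[C@H]1c2c(cc(O)c(O)c2O)C(=O)O[C@@H]1C(=O)O | target

**Step count and risks**

Total steps: 7. Longest linear sequence: 7 (from 1; compounds 5 and 7 are bought).

Three steps most likely to fail: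

Step 5 (the new anodic oxylactonization). The risks are slow C-iodination, a second oxidation at C-3, or cathodic reduction of the keto ester. The fallback uses known chemistry, sets out from 9 and comes back at 12. CF3CO2H/CH2Cl2 gives keto acid 10, this time isolated. CuBr2 (2.2 equiv) in EtOAc/CHCl3 at 70 °C brominates the ketone α-carbon (King–Ostrum bromination) to give triethyl (2S,3S)-4-bromo-3-(6-carboxy-2,3,4-trimethoxyphenyl)-5-oxopentane-1,2,5-tricarboxylate F1 as an epimer mixture. K2CO3 with catalytic n-Bu4NBr in acetone at 23 °C then closes the lactone by carboxylate SN2 displacement (phenacyl-ester-type alkylation); bromide exchange and the acidic C-3 hydrogen funnel both epimers to trans 12.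

Step 4 (carbene-catalysed cycloaddition). The aryl group of 6 carries two ortho substituents that shield the carbon being attacked, and homoenolate pathways can compete. The fallback sets out from 6 and comes back at 9, replacing the carbene-generated enolate by a preformed one under Lewis acid activation. Diethyl succinate is converted (LiN(iPr)2, Me3SiCl, THF, -78 °C) into ethyl (3E)-4-ethoxy-4-[(trimethylsilyl)oxy]but-3-enoate F2. Cu(OTf)2 with (S,S)-2,2'-(propane-2,2-diyl)bis(4-tert-butyl-4,5-dihydro-1,3-oxazole) (10 mol%) chelates the α-keto ester of 6 and catalyses the Mukaiyama–Michael addition in CH2Cl2 at -78 °C. (CF3)2CHOH is present to take up the silyl group, so 9 is released directly. The ketene acetal geometry selects the C-2 epimer and the ligand antipode the absolute sense; the pairing giving (2S,3S) is used.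

Step 7 (one-pot global dealkylation). Five groups must be cleaved on a polar polyacid, with risk of incomplete ester cleavage or lactone opening by bromide. The fallback sets out from 13 and comes back at 14 by staged deprotection. LiOH in THF/H2O at 0 °C saponifies both ethyl esters; the lactone opens and re-closes on acidification with HCl, giving (2S)-2-[(3S,4S)-3-carboxy-5,6,7-trimethoxy-1-oxo-3,4-dihydro-1H-isochromen-4-yl]butanedioic acid F3. BCl3 with n-Bu4NI in CH2Cl2 (-78 → 0 °C) then removes only the three methyl ethers.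

**Further compounds**

F1 | step 5 | triethyl (2S,3S)-4-bromo-3-(6-carboxy-2,3,4-trimethoxyphenyl)-5-oxopentane-1,2,5-tricarboxylate (both C-4 epimers) | CCOC(=O)C[C@H](C(=O)OCC)[C@H](C(Br)C(=O)C(=O)OCC)c1c(C(=O)O)cc(OC)c(OC)c1OC
F2 | step 4 | ethyl (3E)-4-ethoxy-4-[(trimethylsilyl)oxy]but-3-enoate | CCOC(=O)C/C=C(\OCC)O[Si](C)(C)C
F3 | step 7 | (2S)-2-[(3S,4S)-3-carboxy-5,6,7-trimethoxy-1-oxo-3,4-dihydro-1H-isochromen-4-yl]butanedioic acid | O=C(O)C[C@H](C(=O)O)[C@H]1c2c(cc(OC)c(OC)c2OC)C(=O)O[C@@H]1C(=O)O
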